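**Retrosynthetic overview** (eudesmane numbering: ring A = C1–C5/C10, ring B = C5–C10, isopropenyl C11–C13 on C7, C14 on C10, C15 on C4)
1. The C3 angelate goes on last; the cis 3β-OH/4β-OAc pair is traced to a C3=C4 alkene (Woodward cis-hydroxylation on the face of the C10 methyl), and that alkene with C15 to a C4 ketone (enol triflate, Negishi methylation).
2. Key disconnection: the C6–C7 bond of ring B, cut as a retro-Michael of the C4/C8 1,5-diketone; donor = dienolate of the C8 ketone whose α-carbon C7 already carries the oxygen (as MOM ether) and the isopropenyl group, acceptor = exo-methylene ketone C4(=O)–C5=C6H2 on ring A.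
3. Enabling feature: C7 is α to the ring B ketone C8 and allylic to C11=C12 (doubly acidic), while C6 lies β to C4, the oxygen-bearing carbon of ring A; the chain C4–C5–C6–C7–C8 is a 1,5-dioxygenated array that becomes a Michael retron once C4 is at the ketone level.
4. Precursor: C7–C8 by γ-alkoxyallylboration of a C8 aldehyde (ozonolysis of an allyl group), C6 by Mannich methylenation of a regiodefined enol silane, C10 (the only stereocentre carried into the key step) by copper-catalysed asymmetric conjugate addition of Me3Al to 3-allylcyclohexenone.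
5. Ring order: ring A comes from 3-ethoxycyclohexenone (step 1); ring B is closed in step 9, which sets C7 and C5; C3 and C4 are set in step 13.

Key step: step 9

Assumption: 17 and 18 are carried as mixtures of epimers at the side-chain carbons that become C7 and C8, because step 8 removes the C8 centre and step 9 turns both C7 epimers into one dienolate; α means the face opposite to the C10 methyl, β the same face.

**Step 1**
Reactants: 1 3-ethoxycyclohex-2-en-1-one
Product: 3 3-(prop-2-en-1-yl)cyclohex-2-en-1-one, via bromomagnesium alkoxide 2 (not isolated)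
Conditions: CH2=CHCH2MgBr, Et2O, 0 °C; then 1 M HCl, 0 °C
Reagents that add atoms: allylmagnesium bromide, C=CC[Mg]Br
Why: Stork–Danheiser sequence (1,2-addition to the vinylogous ester, then acid hydrolysis of the enol ether with allylic transposition) should give the 3-allyl enone, and no stereocentre is formed.

**Step 2**
Reactants: 3 3-(prop-2-en-1-yl)cyclohex-2-en-1-one
Product: 5 trimethyl{[(3R)-3-methyl-3-(prop-2-en-1-yl)cyclohex-1-en-1-yl]oxy}silane, via dimethylaluminium enolate 4 (not isolated)
Conditions: Me3Al, Cu(O2C-C4H3S) (copper thiophene-2-carboxylate, 2 mol%), binaphthol-derived N,N-bis(1-phenylethyl)phosphoramidite (4 mol%, the enantiomer that gives R), Et2O, −30 °C; then Me3SiOTf, −30 to 0 °C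
Reagents that add atoms: trimethylaluminium, C[Al](C)C; trimethylsilyl trifluoromethanesulfonate, C[Si](C)(C)OS(=O)(=O)C(F)(F)F
Why: Copper-catalysed asymmetric conjugate addition of a trialkylaluminium to a 3-substituted cyclohexenone is a well-precedented route to all-carbon quaternary centres, the chiral copper–phosphoramidite complex choosing the enone face for methyl delivery (C10, R), and O-silylation of the aluminium enolate stores the enolate regiochemistry toward C5.

**Step 3**
Reactants: 5 trimethyl{[(3R)-3-methyl-3-(prop-2-en-1-yl)cyclohex-1-en-1-yl]oxy}silane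
Product: 8 (3R)-3-methyl-2-methylidene-3-(prop-2-en-1-yl)cyclohexan-1-one, via Mannich base 6 (not isolated), via methiodide 7 (not isolated)
Conditions: CH2=NMe2+ I−, CH2Cl2, 23 °C; then MeI, 23 °C, concentrate; then DBU, CH2Cl2, 23 °C
Reagents that add atoms: dimethyl(methylidene)ammonium iodide, C=[N+](C)C.[I-]
Why: Mannich reaction of the regiodefined silyl enol ether at C5, N-methylation and E1cB loss of trimethylamine is the standard α-methylenation of a ketone and places C6 on C5 only; the transient C5 stereocentre is erased in the elimination.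

**Step 4**
Reactants: 8 (3R)-3-methyl-2-methylidene-3-(prop-2-en-1-yl)cyclohexan-1-one
Product: 10 2-[(1R)-1-methyl-2-methylidene-3-oxocyclohexyl]acetaldehyde, via secondary ozonide 9 (not isolated)
Conditions: O3 (1.0 equiv, titrated solution), CH2Cl2, −78 °C; then Me2S, −78 to 23 °C
Reagents that add atoms: ozone, [O-][O+]=O
Why: Ozonolysis with reductive work-up should cleave only the electron-rich monosubstituted alkene, which reacts much faster than the electron-poor enone double bond when one equivalent of ozone is used; C10 is untouched.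

**Step 5**
Reactants: 11 2-methylprop-2-en-1-ol
Product: 12 3-(methoxymethoxy)-2-methylprop-1-ene
Conditions: MeOCH2Cl, iPr2NEt, CH2Cl2, 0 to 23 °C
Reagents that add atoms: chloromethyl methyl ether, COCCl
Why: Base-mediated O-alkylation gives the methoxymethyl ether, an acetal that tolerates sBuLi and, unlike a silyl group, cannot migrate in the dienolate of step 9.

**Step 6**
Reactants: 12 3-(methoxymethoxy)-2-methylprop-1-ene
Product: 15 2-[(2Z)-3-(methoxymethoxy)-2-methylprop-2-en-1-yl]-4,4,5,5-tetramethyl-1,3,2-dioxaborolane, via allyllithium 13 (not isolated), via borate complex 14 (not isolated)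
Conditions: sBuLi, THF, −78 °C; then 2-isopropoxy-4,4,5,5-tetramethyl-1,3,2-dioxaborolane, −78 °C; then HCl (Et2O), −78 to 23 °C
Reagents that add atoms: 2-isopropoxy-4,4,5,5-tetramethyl-1,3,2-dioxaborolane, CC(C)OB1OC(C)(C)C(C)(C)O1
Why: α-Lithiation of the allylic ether gives the oxygen-chelated Z-alkoxyallyl anion, which is borylated at the carbon remote from oxygen, the established preparation of Z-γ-alkoxyallylboronates.

**Step 7**
Reactants: 10 2-[(1R)-1-methyl-2-methylidene-3-oxocyclohexyl]acetaldehyde; 15 2-[(2Z)-3-(methoxymethoxy)-2-methylprop-2-en-1-yl]-4,4,5,5-tetramethyl-1,3,2-dioxaborolane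
Product: 17 (3R)-3-[2-hydroxy-3-(methoxymethoxy)-4-methylpent-4-en-1-yl]-3-methyl-2-methylidenecyclohexan-1-one (syn diastereomers in the side chain), via borate ester 16 (not isolated)
Conditions: CH2Cl2, 23 °C, 48 h; then aqueous NaHCO3
Reagents that add atoms: none
Why: Allylboration through a closed chair transition state joins the oxygen-bearing γ-carbon (C7) to the aldehyde carbon (C8) and spares the enone because pinacol allylboronates do not add to ketones; the two new centres form as a syn pair without control relative to C10, which is harmless since C8 is oxidised in step 8 and C7 is planarised in step 9.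

**Step 8**
Reactants: 17 (3R)-3-[2-hydroxy-3-(methoxymethoxy)-4-methylpent-4-en-1-yl]-3-methyl-2-methylidenecyclohexan-1-one
Product: 18 (3R)-3-[3-(methoxymethoxy)-4-methyl-2-oxopent-4-en-1-yl]-3-methyl-2-methylidenecyclohexan-1-one (both epimers at the MOM-bearing carbon)
Conditions: 1,1,1-triacetoxy-1,1-dihydro-1,2-benziodoxol-3(1H)-one, NaHCO3, CH2Cl2, 0 to 23 °C
Reagents that add atoms: none
Why: Buffered periodinane oxidation of a secondary alcohol to the ketone runs under neutral conditions that should leave the enone and the β,γ-unsaturated α-alkoxy ketone intact; the C8 stereocentre disappears.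

**Step 9**
Reactants: 18 (3R)-3-[3-(methoxymethoxy)-4-methyl-2-oxopent-4-en-1-yl]-3-methyl-2-methylidenecyclohexan-1-one
Product: 19 (5R,7S,10R)-7-(methoxymethoxy)-15-noreudesm-11-ene-4,8-dione (trans-decalin; 7α-OMOM, 7β-isopropenyl, 5α-H)
Conditions: DBU (1.0 equiv), MeCN (0.02 M), 23 °C, then 50 °C
Reagents that add atoms: none
Why: DBU removes the doubly activated C7–H (α to the C8 ketone, allylic to C11=C12) of either C7 epimer of 18, so both converge on one extended dienolate whose α-carbon C7 adds to C6, the unsubstituted β-terminus of the exo-methylene ketone on ring A, and the resulting C4 enolate is protonated at C5. The closest known reaction type is the base-mediated intramolecular Michael addition of a ketone enolate to an enone giving a 1,5-diketone (first stage of a Robinson annulation), here through the α-carbon of a dienolate as in deconjugative α-alkylations. Ring B, the only ring formed, closes in the 6-endo-trig mode with respect to the C5=C6 acceptor (enolate double bond endocyclic). C7 is controlled by a chair-like transition state in which the one-carbon link C9 holds C7 over the enone face anti to the C10 methyl and the metal-free E-dienolate (O− anti to OMOM, isopropenyl syn to O−) places OMOM axial (α) and isopropenyl equatorial (β), which is also the thermodynamically preferred epimer and is reachable by retro-Michael/Michael equilibration at 50 °C; C5 is set by protonation and base equilibration next to the C4 ketone to the trans ring fusion. The step needs attack through C7 and not the γ-terminus C12 (that would need an eight-membered ring), conjugate and not aldol addition at C4 (reversible, the diketone is the sink) and intra- over intermolecular reaction (high dilution), and the absence of a chelating metal cation secures the dienolate geometry.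

**Step 10**
Reactants: 19 (5R,7S,10R)-7-(methoxymethoxy)-15-noreudesm-11-ene-4,8-dione
Product: 21 (5R,7S,10R)-7-(methoxymethoxy)-8-oxo-15-noreudesma-3,11-dien-4-yl trifluoromethanesulfonate, via lithium enolate 20 (not isolated)
Conditions: LiN(iPr)2 (1.1 equiv), THF, −78 °C; then PhNTf2, −78 to 0 °C
Reagents that add atoms: N-phenylbis(trifluoromethanesulfonimide), O=S(=O)(N(c1ccccc1)S(=O)(=O)C(F)(F)F)C(F)(F)F
Why: Kinetic enolisation followed by O-sulfonylation should take the unhindered C3 methylene of the C4 ketone and not the ring-fusion methine C5 or the neopentylic C9 of the C8 ketone, which is shielded by the quaternary C7 and the axial C10 methyl; no stereocentre is created.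

**Step 11**
Reactants: 21 (5R,7S,10R)-7-(methoxymethoxy)-8-oxo-15-noreudesma-3,11-dien-4-yl trifluoromethanesulfonate
Product: 22 (5R,7S,10R)-7-(methoxymethoxy)eudesma-3,11-dien-8-one
Conditions: MeZnCl, Pd(PPh3)4 (5 mol%), THF, 50 °C
Reagents that add atoms: methylzinc chloride, C[Zn]Cl
Why: Negishi coupling (oxidative addition of zerovalent palladium to the alkenyl triflate, transmetalation, reductive elimination) installs C15 with the double bond fixed at C3=C4, and the organozinc reagent leaves the hindered C8 ketone alone.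

**Step 12**
Reactants: 22 (5R,7S,10R)-7-(methoxymethoxy)eudesma-3,11-dien-8-one
Product: 24 (5R,7S,10R)-7-hydroxyeudesma-3,11-dien-8-one, via dimethylborinate 23 (not isolated)
Conditions: Me2BBr, CH2Cl2, −78 °C; then aqueous NaHCO3, THF
Reagents that add atoms: none
Why: Lewis acid cleavage of the methoxymethyl acetal by bromodimethylborane takes place at the acetal carbon at −78 °C, so the C7–O bond and its configuration, both alkenes and the ketone remain untouched.

**Step 13**
Reactants: 24 (5R,7S,10R)-7-hydroxyeudesma-3,11-dien-8-one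
Product: 27 (3S,4R,5R,7S,10R)-4-acetoxy-3,7-dihydroxyeudesm-11-en-8-one, via iodo acetate 25 (not isolated), via acetoxonium acetate 26 (not isolated)
Conditions: I2 (1.05 equiv), AgOAc (2.2 equiv), AcOH, 23 °C; then H2O (2 equiv), 60 °C
Reagents that add atoms: silver acetate, CC(=O)[O-].[Ag+]; water, O
Why: In the Woodward cis-hydroxylation the iodonium ion forms on the less hindered α face of the electron-rich trisubstituted C3=C4 alkene, acetate opens it trans-diaxially at the tertiary C4 from the β face, the neighbouring acetate displaces the axial C3 iodide with inversion to a cis-fused β-acetoxonium ion, and water opens this with the axial C4 oxygen keeping the acetyl group, so that C3 (S) and C4 (R) are set on the face of the C10 methyl and the acetate sits on the tertiary oxygen.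

**Step 14**
Reactants: 27 (3S,4R,5R,7S,10R)-4-acetoxy-3,7-dihydroxyeudesm-11-en-8-one
Product: 28 (3S,4R,5R,7S,10R)-4-acetoxy-7-hydroxy-8-oxoeudesm-11-en-3-yl (2Z)-2-methylbut-2-enoate (CNP0381775.1)
Conditions: angelic acid, 2,4,6-Cl3C6H2COCl, Et3N, toluene, 23 °C; then 27, toluene, 75 °C
Reagents that add atoms: angelic acid, C/C=C(/C)C(=O)O
Why: Yamaguchi-type esterification through the preformed mixed anhydride, without a nucleophilic catalyst so that Z to E isomerisation of the angeloyl group is suppressed, should acylate the secondary equatorial C3 hydroxyl in preference to the tertiary C7 hydroxyl; no stereocentre changes.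

**Compound list**
1 | 3-ethoxycyclohex-2-en-1-one | CCOC1=CC(=O)CCC1 | starting material
2 | bromomagnesium 3-ethoxy-1-(prop-2-en-1-yl)cyclohex-2-en-1-olate (not isolated) | CCOC1=CC(CC=C)(O[Mg]Br)CCC1 | intermediate
3 | 3-(prop-2-en-1-yl)cyclohex-2-en-1-one | C=CCC1=CC(=O)CCC1 | intermediate
4 | dimethylaluminium (3R)-3-methyl-3-(prop-2-en-1-yl)cyclohex-1-en-1-olate (not isolated) | C[Al](C)OC1=C[C@](C)(CCC1)CC=C | intermediate
5 | trimethyl{[(3R)-3-methyl-3-(prop-2-en-1-yl)cyclohex-1-en-1-yl]oxy}silane | C[Si](C)(C)OC1=C[C@](C)(CCC1)CC=C | intermediate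
6 | (3R)-2-[(dimethylamino)methyl]-3-methyl-3-(prop-2-en-1-yl)cyclohexan-1-one, both C2 epimers (not isolated) | CN(C)CC1C(=O)CCC[C@]1(C)CC=C | intermediate
7 | {[(2R)-2-methyl-6-oxo-2-(prop-2-en-1-yl)cyclohexyl]methyl}trimethylammonium iodide (not isolated) | C[N+](C)(C)CC1C(=O)CCC[C@]1(C)CC=C.[I-] | intermediate
8 | (3R)-3-methyl-2-methylidene-3-(prop-2-en-1-yl)cyclohexan-1-one | C=C1C(=O)CCC[C@]1(C)CC=C | intermediate
9 | (3R)-3-methyl-2-methylidene-3-(1,2,4-trioxolan-3-ylmethyl)cyclohexan-1-one (not isolated) | C=C1C(=O)CCC[C@]1(C)CC2OCOO2 | intermediate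
10 | 2-[(1R)-1-methyl-2-methylidene-3-oxocyclohexyl]acetaldehyde | C=C1C(=O)CCC[C@]1(C)CC=O | intermediate
11 | 2-methylprop-2-en-1-ol | C=C(C)CO | starting material
12 | 3-(methoxymethoxy)-2-methylprop-1-ene | C=C(C)COCOC | intermediate
13 | [(2Z)-3-(methoxymethoxy)-2-methylprop-2-en-1-yl]lithium (not isolated) | [Li]C/C(C)=C\OCOC | intermediate
14 | lithium 2-isopropoxy-2-[(2Z)-3-(methoxymethoxy)-2-methylprop-2-en-1-yl]-4,4,5,5-tetramethyl-1,3,2-dioxaborolan-2-uide (not isolated) | [Li+].CC(C)O[B-]1(C/C(C)=C\OCOC)OC(C)(C)C(C)(C)O1 | intermediate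
15 | 2-[(2Z)-3-(methoxymethoxy)-2-methylprop-2-en-1-yl]-4,4,5,5-tetramethyl-1,3,2-dioxaborolane | CC1(C)OB(C/C(C)=C\OCOC)OC1(C)C | intermediate
16 | pinacol borate ester of 17 (O-boryl on the side-chain carbinol; not isolated) | C=C1C(=O)CCC[C@]1(C)CC(OB2OC(C)(C)C(C)(C)O2)C(OCOC)C(C)=C | intermediate
17 | (3R)-3-[2-hydroxy-3-(methoxymethoxy)-4-methylpent-4-en-1-yl]-3-methyl-2-methylidenecyclohexan-1-one (syn side-chain diastereomers) | C=C1C(=O)CCC[C@]1(C)CC(O)C(OCOC)C(C)=C | intermediate
18 | (3R)-3-[3-(methoxymethoxy)-4-methyl-2-oxopent-4-en-1-yl]-3-methyl-2-methylidenecyclohexan-1-one (both side-chain epimers) | C=C1C(=O)CCC[C@]1(C)CC(=O)C(OCOC)C(C)=C | intermediate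
19 | (5R,7S,10R)-7-(methoxymethoxy)-15-noreudesm-11-ene-4,8-dione | C=C(C)[C@@]1(OCOC)C[C@@H]2[C@](C)(CCCC2=O)CC1=O | intermediate
20 | lithium C3=C4 enolate of 19 (not isolated) | C=C(C)[C@@]1(OCOC)C[C@@H]2[C@](C)(CCC=C2O[Li])CC1=O | intermediate
21 | (5R,7S,10R)-7-(methoxymethoxy)-8-oxo-15-noreudesma-3,11-dien-4-yl trifluoromethanesulfonate | C=C(C)[C@@]1(OCOC)C[C@@H]2[C@](C)(CCC=C2OS(=O)(=O)C(F)(F)F)CC1=O | intermediate
22 | (5R,7S,10R)-7-(methoxymethoxy)eudesma-3,11-dien-8-one | C=C(C)[C@@]1(OCOC)C[C@@H]2[C@](C)(CCC=C2C)CC1=O | intermediate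
23 | (5R,7S,10R)-7-[(dimethylboranyl)oxy]eudesma-3,11-dien-8-one (not isolated) | C=C(C)[C@@]1(OB(C)C)C[C@@H]2[C@](C)(CCC=C2C)CC1=O | intermediate
24 | (5R,7S,10R)-7-hydroxyeudesma-3,11-dien-8-one | C=C(C)[C@@]1(O)C[C@@H]2[C@](C)(CCC=C2C)CC1=O | intermediate
25 | (3R,4R,5R,7S,10R)-4-acetoxy-7-hydroxy-3-iodoeudesm-11-en-8-one (3α-I, 4β-OAc; not isolated) | C=C(C)[C@@]1(O)C[C@@H]2[C@](C)(CC[C@@H](I)[C@]2(C)OC(C)=O)CC1=O | intermediate
26 | 3β,4β-(2-methyl-1,3-dioxolan-2-ylium) ion of the 7-hydroxyeudesm-11-en-8-one skeleton, acetate salt (not isolated) | C=C(C)[C@@]1(O)C[C@@H]2[C@](C)(CC[C@@H]3OC(C)=[O+][C@@]32C)CC1=O.CC(=O)[O-] | intermediate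
27 | (3S,4R,5R,7S,10R)-4-acetoxy-3,7-dihydroxyeudesm-11-en-8-one | C=C(C)[C@@]1(O)C[C@@H]2[C@](C)(CC[C@H](O)[C@]2(C)OC(C)=O)CC1=O | intermediate
28 | (3S,4R,5R,7S,10R)-4-acetoxy-7-hydroxy-8-oxoeudesm-11-en-3-yl (2Z)-2-methylbut-2-enoate | C=C(C)[C@@]1(O)C[C@@H]2[C@](C)(CC[C@H](OC(=O)/C(C)=C\C)[C@]2(C)OC(C)=O)CC1=O | target

**Totals:** 14 steps in all; longest linear sequence 12 steps (steps 1–4 and 7–14; steps 5 and 6 are a two-step branch).

**Steps most likely to fail**

Step 13 (Woodward cis-hydroxylation). The iodonium chemistry may also engage the isopropenyl double bond. The acetoxonium ion may open, or the product may equilibrate by acyl migration in warm acetic acid, so that the acetyl group ends on O3. Attack may also begin on the wrong face. The fallback sets out from 22 and returns at 27. Buffered peracid epoxidation (mCPBA, NaHCO3, CH2Cl2, 0 °C) of the more electron-rich C3=C4 alkene from the α face should give (3R,4S,5R,7S,10R)-3,4-epoxy-7-(methoxymethoxy)eudesm-11-en-8-one F1. Acetic acid should open it trans-diaxially at the tertiary C4 from the β face to (3R,4R,5R,7S,10R)-4-acetoxy-3-hydroxy-7-(methoxymethoxy)eudesm-11-en-8-one F2, whose 3α-hydroxyl is trans to the acetate and cannot take it over. Periodinane oxidation should give (4R,5R,7S,10R)-4-acetoxy-7-(methoxymethoxy)eudesm-11-ene-3,8-dione F3. Luche reduction (NaBH4, CeCl3, MeOH, −78 °C; axial hydride from the α face, C8 being shielded) should give (3S,4R,5R,7S,10R)-4-acetoxy-3-hydroxy-7-(methoxymethoxy)eudesm-11-en-8-one F4. Me2BBr as in step 12 then gives 27.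

Step 9 (key Michael closure). Closure may pass through a boat-like or cation-chelated arrangement and give poor control at C7. It may stall after isomerisation of 18 to the conjugated enol ether, or be overtaken by intermolecular Michael addition. The fallback sets out from 10 and returns at 19. Addition of 2-methylprop-1-enylmagnesium bromide at −78 °C should give (3R)-3-(2-hydroxy-4-methylpent-3-en-1-yl)-3-methyl-2-methylidenecyclohexan-1-one F5, and MnO2 oxidation (3R)-3-methyl-2-methylidene-3-(4-methyl-2-oxopent-3-en-1-yl)cyclohexan-1-one F6. Catalytic KOtBu in tBuOH/THF should close ring B through the α-carbon of the extended dienolate (deconjugative Michael addition) to (5R,7R,10R)-15-noreudesm-11-ene-4,8-dione F7, in which C5 and C7 both carry an enolisable hydrogen and settle under simple base equilibration; any conjugated 7(11)-ene isomer gives the same dienolate in the next operation. KN(SiMe3)2 with equilibration to the extended dienolate, then 2-(phenylsulfonyl)-3-phenyloxaziridine, should hydroxylate C7 by axial attack on the α face to (5R,7S,10R)-7-hydroxy-15-noreudesm-11-ene-4,8-dione F8. MeOCH2Cl with iPr2NEt at 40 °C returns to 19.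

Step 10 (regioselective enol triflate). Deprotonation may occur at C9 or C5 instead of C3, or the enolate may equilibrate before sulfonylation. The fallback sets out from 19 and returns at 22. MeLi with CeCl3 in THF at −78 °C should add to the less shielded C4 ketone from the α face to (4S,5R,7S,10R)-4-hydroxy-7-(methoxymethoxy)eudesm-11-en-8-one F9. Methyl N-(triethylammoniosulfonyl)carbamate in benzene at 50 °C should then dehydrate by syn elimination; only the cis C3 hydrogen and the methyl hydrogens are available because the C5 hydrogen is trans to the hydroxyl. This gives 22, from which any exocyclic isomer must be separated.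

**Further compounds**
F1 | step 13 | (3R,4S,5R,7S,10R)-3,4-epoxy-7-(methoxymethoxy)eudesm-11-en-8-one | C=C(C)[C@@]1(OCOC)C[C@@H]2[C@](C)(CC[C@H]3O[C@]32C)CC1=O
F2 | step 13 | (3R,4R,5R,7S,10R)-4-acetoxy-3-hydroxy-7-(methoxymethoxy)eudesm-11-en-8-one | C=C(C)[C@@]1(OCOC)C[C@@H]2[C@](C)(CC[C@@H](O)[C@]2(C)OC(C)=O)CC1=O
F3 | step 13 | (4R,5R,7S,10R)-4-acetoxy-7-(methoxymethoxy)eudesm-11-ene-3,8-dione | C=C(C)[C@@]1(OCOC)C[C@@H]2[C@](C)(CCC(=O)[C@]2(C)OC(C)=O)CC1=O
F4 | step 13 | (3S,4R,5R,7S,10R)-4-acetoxy-3-hydroxy-7-(methoxymethoxy)eudesm-11-en-8-one | C=C(C)[C@@]1(OCOC)C[C@@H]2[C@](C)(CC[C@H](O)[C@]2(C)OC(C)=O)CC1=O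
F5 | step 9 | (3R)-3-(2-hydroxy-4-methylpent-3-en-1-yl)-3-methyl-2-methylidenecyclohexan-1-one | C=C1C(=O)CCC[C@]1(C)CC(O)C=C(C)C
F6 | step 9 | (3R)-3-methyl-2-methylidene-3-(4-methyl-2-oxopent-3-en-1-yl)cyclohexan-1-one | C=C1C(=O)CCC[C@]1(C)CC(=O)C=C(C)C
F7 | step 9 | (5R,7R,10R)-15-noreudesm-11-ene-4,8-dione | C=C(C)[C@H]1C[C@@H]2[C@](C)(CCCC2=O)CC1=O
F8 | step 9 | (5R,7S,10R)-7-hydroxy-15-noreudesm-11-ene-4,8-dione | C=C(C)[C@@]1(O)C[C@@H]2[C@](C)(CCCC2=O)CC1=O
F9 | step 10 | (4S,5R,7S,10R)-4-hydroxy-7-(methoxymethoxy)eudesm-11-en-8-one | C=C(C)[C@@]1(OCOC)C[C@@H]2[C@](C)(CCC[C@]2(C)O)CC1=O
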